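The furan is opened at O1–C2, the bond between the ring oxygen and the aryl-bearing carbon. Furan atoms C2, C3, C4 and C5 map onto the benzylic CH2, the two alkene carbons and the oxygenated methyl branch of a geranylhydroquinone-type chain. An acyclic allyl arene therefore already contains the whole skeleton. In one operation DDQ removes a hydride from the CH2 that is benzylic as well as allylic, the cis hydroxymethyl oxygen closes the 2,5-dihydrofuran, and a second equivalent aromatises it. The precursor is an (S,E)-configured 2-(hydroxymethyl)allyl arene carrying the senecioate ester and MOM-protected phenols. Its geometry derives from hydroxyl-directed trans-hydrostannation of an enantioenriched propargylic alcohol.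

Key step: step 11

Remark: the furan is numbered O1, C2 (aryl), C3, C4 (side chain), C5. The target stereocentre reads (S), and because O > unsaturated carbon > CH2 > H holds in every intermediate, the descriptor stays (S) from step 6 to the end. By the sequence rules the alkene of the cyclisation precursor is (E), which is the isomer with CH2OH cis to the benzylic CH2. The C-silylated propargyl bromide, both acids and (tributylstannyl)methanol are taken as purchased.

Step 1
Reactants: 1 hydroquinone
Product: 2 1,4-bis(methoxymethoxy)benzene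
Conditions: MOMCl (2.6 equiv), i-Pr2NEt (3 equiv), CH2Cl2, 0 °C → rt
Reagents that add atoms: chloromethyl methyl ether, COCCl
Why: Base-mediated O-alkylation of both phenols with a very reactive α-chloro ether (Williamson-type acetal formation) is routine, and the MOM groups later direct lithiation, keep the ring electron-rich for the oxidation and leave under buffered conditions.

Step 2
Reactants: 2 1,4-bis(methoxymethoxy)benzene; 3 (3-bromoprop-1-yn-1-yl)trimethylsilane
Product: 6 {3-[2,5-bis(methoxymethoxy)phenyl]prop-1-yn-1-yl}trimethylsilane, via aryllithium 4 (not isolated), via arylmagnesium bromide 5 (not isolated)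
Conditions: n-BuLi, THF, 0 °C; MgBr2·OEt2, 0 °C; CuBr·SMe2 (10 mol %), 3, 0 °C → rt
Reagents that add atoms: none
Why: Directed ortho-metalation beside a MOM ether (the four ring C–H bonds are equivalent, so only one aryllithium can form) followed by lithium-to-magnesium exchange and copper-catalysed SN2 coupling is standard, and the silyl cap on the electrophile removes the acidic alkyne proton and blocks SN2' attack, the two ways in which unprotected propargyl bromide would lead to quenching of the aryl metal and to allene formation.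

Step 3
Reactants: 6 {3-[2,5-bis(methoxymethoxy)phenyl]prop-1-yn-1-yl}trimethylsilane
Product: 7 1,4-bis(methoxymethoxy)-2-(prop-2-yn-1-yl)benzene
Conditions: K2CO3 (0.2 equiv), MeOH, 0 °C → rt, short contact
Reagents that add atoms: none
Why: Carbonate-catalysed methanolysis of the alkynyl C–Si bond (protodesilylation) is fast at or below room temperature, where the benzylic propargylic CH2 should not yet isomerise to the allene.

Step 4
Reactants: 8 4-methylpent-3-enoic acid
Product: 10 N-methoxy-N,4-dimethylpent-3-enamide, via acyl imidazolide 9 (not isolated)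
Conditions: CDI, CH2Cl2, 0 °C → rt; then MeNHOMe·HCl, rt
Reagents that add atoms: N,O-dimethylhydroxylamine hydrochloride, CNOC.Cl
Why: Weinreb amide formation through the acyl imidazolide needs no added amine base, so the β,γ-alkene should stay out of conjugation.

Step 5
Reactants: 7 1,4-bis(methoxymethoxy)-2-(prop-2-yn-1-yl)benzene; 10 N-methoxy-N,4-dimethylpent-3-enamide
Product: 13 1-[2,5-bis(methoxymethoxy)phenyl]-7-methyloct-6-en-2-yn-4-one, via lithium acetylide 11 (not isolated), via tetrahedral lithium alkoxide 12 (not isolated)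
Conditions: n-BuLi (1.0 equiv), THF, −78 °C; 10, −78 → −20 °C; AcOH/THF quench at −78 °C
Reagents that add atoms: none
Why: Weinreb ketone synthesis in which the alkyne C–H, the most acidic site, is lithiated cleanly at low temperature, the chelated adduct prevents a second addition, and the cold acidic quench protonates the released hydroxylamine before it can add to the ynone and avoids base-induced isomerisation of the two activated CH2 groups.

Step 6
Reactants: 13 1-[2,5-bis(methoxymethoxy)phenyl]-7-methyloct-6-en-2-yn-4-one
Product: 14 (S)-1-[2,5-bis(methoxymethoxy)phenyl]-7-methyloct-6-en-2-yn-4-ol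
Conditions: Ru[(S,S)-TsNCH(Ph)CH(Ph)NH](p-cymene) (2 mol %), i-PrOH, rt
Reagents that add atoms: none
Why: Noyori asymmetric transfer hydrogenation of an alkynyl ketone, in which the alkyne takes the place beside the η6-arene that an aryl group occupies in aryl ketones, so the (S,S)-ligand should deliver hydride to the face that gives the (S)-carbinol, while the base-free medium spares the acidic CH2 groups, the alkyne and the prenyl alkene.

Step 7
Reactants: 14 (S)-1-[2,5-bis(methoxymethoxy)phenyl]-7-methyloct-6-en-2-yn-4-ol
Product: 15 (S,Z)-1-[2,5-bis(methoxymethoxy)phenyl]-7-methyl-3-(tributylstannyl)octa-2,6-dien-4-ol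
Conditions: [Cp*RuCl]4 (2.5 mol %), Bu3SnH (1.1 equiv, slow addition), CH2Cl2, rt
Reagents that add atoms: tributyltin hydride, CCCC[SnH](CCCC)CCCC
Why: Ruthenium-catalysed trans-hydrostannation of a propargylic alcohol, in which the O–H···Cl–Ru hydrogen bond steers tin to the alkyne carbon next to the carbinol and H and Sn add to opposite faces, so tin ends cis to the benzylic CH2, exactly where the hydroxymethyl group must later sit, and the stereocentre is untouched.

Step 8
Reactants: 15 (S,Z)-1-[2,5-bis(methoxymethoxy)phenyl]-7-methyl-3-(tributylstannyl)octa-2,6-dien-4-ol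
Product: 16 (S,Z)-1-[2,5-bis(methoxymethoxy)phenyl]-3-iodo-7-methylocta-2,6-dien-4-ol
Conditions: I2 (1.0 equiv, titrated), CH2Cl2, −78 °C
Reagents that add atoms: iodine, II
Why: Iododestannylation is stereoretentive and, when iodine is titrated in at low temperature, far faster than iodoetherification of the prenyl alkene or iodination of the arene.

Step 9
Reactants: 16 (S,Z)-1-[2,5-bis(methoxymethoxy)phenyl]-3-iodo-7-methylocta-2,6-dien-4-ol; 17 3-methylbut-2-enoic acid
Product: 18 (S,Z)-1-[2,5-bis(methoxymethoxy)phenyl]-3-iodo-7-methylocta-2,6-dien-4-yl 3-methylbut-2-enoate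
Conditions: DCC, DMAP (cat.), CH2Cl2, 0 °C → rt
Reagents that add atoms: none
Why: Steglich esterification acylates at oxygen without breaking the C–O bond, so the (S) configuration is kept, and activating the free acid instead of using the acid chloride with an amine base avoids the vinylketene path to the deconjugated ester.

Step 10
Reactants: 18 (S,Z)-1-[2,5-bis(methoxymethoxy)phenyl]-3-iodo-7-methylocta-2,6-dien-4-yl 3-methylbut-2-enoate; 19 (tributylstannyl)methanol
Product: 20 (S,E)-1-[2,5-bis(methoxymethoxy)phenyl]-3-(hydroxymethyl)-7-methylocta-2,6-dien-4-yl 3-methylbut-2-enoate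
Conditions: Pd2(dba)3 (5 mol %), AsPh3 (20 mol %), NMP, 50 °C; rapid filtration through buffered silica, used at once
Reagents that add atoms: none
Why: Stille hydroxymethylation, in which oxidative addition into the C–I bond and transfer of the α-oxygenated CH2OH group retain the alkene geometry, while the weakly donating arsine speeds transmetalation at moderate temperature and makes zerovalent palladium a poor partner for ionising the allylic ester.

Step 11
Reactants: 20 (S,E)-1-[2,5-bis(methoxymethoxy)phenyl]-3-(hydroxymethyl)-7-methylocta-2,6-dien-4-yl 3-methylbut-2-enoate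
Product: 22 (S)-1-{5-[2,5-bis(methoxymethoxy)phenyl]furan-3-yl}-4-methylpent-3-en-1-yl 3-methylbut-2-enoate, via 2,5-dihydrofuran 21 (not isolated)
Conditions: DDQ (2.1 equiv, in portions), 2,6-dichloropyridine (4 equiv), 4 Å MS, ClCH2CH2Cl, 0 °C → rt
Reagents that add atoms: none
Why: DDQ takes a hydride (or an electron followed by a hydrogen atom) from the one CH2 that is both benzylic to the 2,5-dialkoxyarene and allylic, giving a cation that the ortho MOM oxygen stabilises as a quinone-methide-type oxocarbenium ion, and the hydroxymethyl oxygen, held cis to this carbon by the (E)-alkene, forms O1–C2 to give 2,5-dihydrofuran 21. The ring closes in a 5-exo-trig mode with respect to the exocyclic C=C of that resonance form (it would count as 5-endo only if the ion were a pure allyl cation), which is the same closure as in the acid-catalysed cyclodehydration of (Z)-1-arylbut-2-ene-1,4-diols. C2–H of 21 is benzylic, allylic and α to oxygen, so the second equivalent of DDQ should remove it faster than the first oxidation runs, and loss of a C5 proton from the resulting oxocarbenium ion aromatises the ring. The closest known reaction types are the DDQ-mediated oxidative C–H etherification of electron-rich benzylic or allylic positions by tethered alcohols and the DDQ dehydrogenation of 2,5-dihydrofurans, and only their combination in one flask on this substrate remains to be shown. No lasting stereocentre is made: C2 of 21 forms without control and is erased, while the (S)-carbinol carbon is never a cationic centre and its own C–H bond is deactivated by the acyloxy group. The step needs attack at the benzylic CH2 rather than at the prenyl allylic positions or the primary carbinol C–H, which the easily oxidised dialkoxyarene secures, and the sieves, the weak pyridine base and the limit of two equivalents guard against water capture, acid from the spent oxidant and over-oxidation of the aryl furan.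

Step 12
Reactants: 22 (S)-1-{5-[2,5-bis(methoxymethoxy)phenyl]furan-3-yl}-4-methylpent-3-en-1-yl 3-methylbut-2-enoate
Product: 24 (S)-1-[5-(2,5-dihydroxyphenyl)furan-3-yl]-4-methylpent-3-en-1-yl 3-methylbut-2-enoate, via bis(trimethylsilyl) ether 23 (not isolated)
Conditions: TMSOTf, 2,2'-bipyridyl, MeCN, 0 °C → rt, argon; then H2O, rt, degassed work-up
Reagents that add atoms: none
Why: Buffered acetal cleavage in which the silyl triflate–bipyridyl pair turns aryl MOM ethers into aryl trimethylsilyl ethers, the methoxymethyl unit leaving as a bipyridinium salt, and water then hydrolyses the labile Si–O bonds near neutrality, so no free strong acid meets the furan, the furylmethyl ester or the prenyl alkene.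

Compound list
1 | hydroquinone | Oc1ccc(O)cc1 | starting material
2 | 1,4-bis(methoxymethoxy)benzene | COCOc1ccc(OCOC)cc1 | intermediate
3 | (3-bromoprop-1-yn-1-yl)trimethylsilane | C[Si](C)(C)C#CCBr | starting material
4 | [2,5-bis(methoxymethoxy)phenyl]lithium | [Li]c1cc(OCOC)ccc1OCOC | intermediate
5 | [2,5-bis(methoxymethoxy)phenyl]magnesium bromide | Br[Mg]c1cc(OCOC)ccc1OCOC | intermediate
6 | {3-[2,5-bis(methoxymethoxy)phenyl]prop-1-yn-1-yl}trimethylsilane | C[Si](C)(C)C#CCc1cc(OCOC)ccc1OCOC | intermediate
7 | 1,4-bis(methoxymethoxy)-2-(prop-2-yn-1-yl)benzene | C#CCc1cc(OCOC)ccc1OCOC | intermediate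
8 | 4-methylpent-3-enoic acid | CC(C)=CCC(=O)O | starting material
9 | 1-(1H-imidazol-1-yl)-4-methylpent-3-en-1-one | CC(C)=CCC(=O)n1ccnc1 | intermediate
10 | N-methoxy-N,4-dimethylpent-3-enamide | CC(C)=CCC(=O)N(C)OC | intermediate
11 | {3-[2,5-bis(methoxymethoxy)phenyl]prop-1-yn-1-yl}lithium | [Li]C#CCc1cc(OCOC)ccc1OCOC | intermediate
12 | lithium 1-[2,5-bis(methoxymethoxy)phenyl]-4-[methoxy(methyl)amino]-7-methyloct-6-en-2-yn-4-olate (racemic at C4) | CC(C)=CCC(O[Li])(N(C)OC)C#CCc1cc(OCOC)ccc1OCOC | intermediate
13 | 1-[2,5-bis(methoxymethoxy)phenyl]-7-methyloct-6-en-2-yn-4-one | CC(C)=CCC(=O)C#CCc1cc(OCOC)ccc1OCOC | intermediate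
14 | (S)-1-[2,5-bis(methoxymethoxy)phenyl]-7-methyloct-6-en-2-yn-4-ol | CC(C)=CC[C@H](O)C#CCc1cc(OCOC)ccc1OCOC | intermediate
15 | (S,Z)-1-[2,5-bis(methoxymethoxy)phenyl]-7-methyl-3-(tributylstannyl)octa-2,6-dien-4-ol | CC(C)=CC[C@H](O)/C([Sn](CCCC)(CCCC)CCCC)=C/Cc1cc(OCOC)ccc1OCOC | intermediate
16 | (S,Z)-1-[2,5-bis(methoxymethoxy)phenyl]-3-iodo-7-methylocta-2,6-dien-4-ol | CC(C)=CC[C@H](O)/C(I)=C/Cc1cc(OCOC)ccc1OCOC | intermediate
17 | 3-methylbut-2-enoic acid (senecioic acid) | CC(C)=CC(=O)O | starting material
18 | (S,Z)-1-[2,5-bis(methoxymethoxy)phenyl]-3-iodo-7-methylocta-2,6-dien-4-yl 3-methylbut-2-enoate | CC(C)=CC[C@H](OC(=O)C=C(C)C)/C(I)=C/Cc1cc(OCOC)ccc1OCOC | intermediate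
19 | (tributylstannyl)methanol | OC[Sn](CCCC)(CCCC)CCCC | starting material
20 | (S,E)-1-[2,5-bis(methoxymethoxy)phenyl]-3-(hydroxymethyl)-7-methylocta-2,6-dien-4-yl 3-methylbut-2-enoate (CH2OH cis to the benzylic CH2) | CC(C)=CC[C@H](OC(=O)C=C(C)C)/C(CO)=C/Cc1cc(OCOC)ccc1OCOC | intermediate
21 | (1S)-1-{5-[2,5-bis(methoxymethoxy)phenyl]-2,5-dihydrofuran-3-yl}-4-methylpent-3-en-1-yl 3-methylbut-2-enoate (both epimers at the aryl-bearing ring carbon) | CC(C)=CC[C@H](OC(=O)C=C(C)C)C1=CC(c2cc(OCOC)ccc2OCOC)OC1 | intermediate
22 | (S)-1-{5-[2,5-bis(methoxymethoxy)phenyl]furan-3-yl}-4-methylpent-3-en-1-yl 3-methylbut-2-enoate | CC(C)=CC[C@H](OC(=O)C=C(C)C)c1coc(-c2cc(OCOC)ccc2OCOC)c1 | intermediate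
23 | (S)-1-{5-[2,5-bis(trimethylsilyloxy)phenyl]furan-3-yl}-4-methylpent-3-en-1-yl 3-methylbut-2-enoate | CC(C)=CC[C@H](OC(=O)C=C(C)C)c1coc(-c2cc(O[Si](C)(C)C)ccc2O[Si](C)(C)C)c1 | intermediate
24 | (S)-1-[5-(2,5-dihydroxyphenyl)furan-3-yl]-4-methylpent-3-en-1-yl 3-methylbut-2-enoate | CC(C)=CC[C@H](OC(=O)C=C(C)C)c1coc(-c2cc(O)ccc2O)c1 | target

Total step count: 12. Longest linear sequence: 11 (steps 1–3 and 5–12, from hydroquinone). Step 4 is a one-step branch.

Three steps most likely to fail

Step 11.
- **What may go wrong:** The primary allylic alcohol may be oxidised before C–H abstraction. The cation may lose its alkene geometry before capture, or lose a proton towards a conjugated diene. The electron-rich aryl furan may be over-oxidised.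
- **Fallback (sets out from 2, comes back at 22):** The oxidative closure is given up and both substituents are attached to a preformed furan by known reactions.
  - Compound 2 is lithiated as in step 2 to 4 and transmetalated with ZnCl2 to [2,5-bis(methoxymethoxy)phenyl]zinc chloride F1.
  - Negishi coupling of this reagent with commercial 2,4-dibromofuran (Pd(PPh3)4, THF, rt) should occur at the more reactive C–Br bond next to oxygen and give 4-bromo-2-[2,5-bis(methoxymethoxy)phenyl]furan F2.
  - Bromine–lithium exchange (n-BuLi, Et2O, −78 °C) gives {5-[2,5-bis(methoxymethoxy)phenyl]furan-3-yl}lithium F3.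
  - Acylation with Weinreb amide 10 gives 1-{5-[2,5-bis(methoxymethoxy)phenyl]furan-3-yl}-4-methylpent-3-en-1-one F4.
  - Reduction with (−)-Ipc2BCl (THF, −25 °C) treats the furyl group as the large substituent, as it does the aryl group of aryl alkyl ketones. It should give (S)-1-{5-[2,5-bis(methoxymethoxy)phenyl]furan-3-yl}-4-methylpent-3-en-1-ol F5.
  - Steglich esterification with 17 as in step 9 gives 22.

Step 10.
- **What may go wrong:** Transfer of the CH2OH group may be slow, which would let butyl transfer or protodeiodination compete. Zerovalent palladium may ionise the allylic ester, or the alkenylpalladium intermediate may eliminate the acyloxy group. The pendant enoate may undergo carbopalladation. The acyl group may migrate to the new primary hydroxyl.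
- **Fallback (sets out from 16, comes back at 20):** The coupling is moved ahead of the esterification, so that no allylic ester meets palladium.
  - Compounds 16 and 19 are coupled under classical conditions (Pd(PPh3)4, toluene, 90 °C) to (S,E)-1-[2,5-bis(methoxymethoxy)phenyl]-3-(hydroxymethyl)-7-methylocta-2,6-dien-4-ol F6.
  - The primary hydroxyl is silylated selectively (TBSCl, imidazole, CH2Cl2, −20 °C) to the mono(tert-butyldimethylsilyl) ether F7.
  - Steglich esterification with 17 gives the silylated ester F8.
  - HF·pyridine buffered with pyridine (THF, 0 °C) frees the primary alcohol to give 20.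

Step 12.
- **What may go wrong:** The furylmethyl ester may ionise under silyl Lewis acid activation, the furan may degrade, acetal cleavage may stay incomplete, or the liberated hydroquinone may oxidise in air.
- **Fallback (sets out from 18, comes back at 24):** The acetal cleavage is moved to a stage without furan or furylmethyl ester, and the last step becomes a fluoride desilylation.
  - Compound 18, whose iodoalkene disfavours ionisation, is treated with p-TsOH·H2O (cat.) in MeOH at 40 °C to give the free hydroquinone iodo ester F9.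
  - Immediate silylation (TBSCl, imidazole, DMF) gives the bis(tert-butyldimethylsilyl) ether F10.
  - Stille hydroxymethylation with 19 as in step 10 gives the bis-silyl cyclisation precursor F11.
  - DDQ under the conditions of step 11 leads through the bis-silyl 2,5-dihydrofuran F12 to the bis-silyl furan F13.
  - TBAF buffered with AcOH (THF, 0 °C) releases 24.

Further compounds
F1 | step 11 | [2,5-bis(methoxymethoxy)phenyl]zinc chloride | Cl[Zn]c1cc(OCOC)ccc1OCOC
F2 | step 11 | 4-bromo-2-[2,5-bis(methoxymethoxy)phenyl]furan | Brc1coc(-c2cc(OCOC)ccc2OCOC)c1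
F3 | step 11 | {5-[2,5-bis(methoxymethoxy)phenyl]furan-3-yl}lithium | [Li]c1coc(-c2cc(OCOC)ccc2OCOC)c1
F4 | step 11 | 1-{5-[2,5-bis(methoxymethoxy)phenyl]furan-3-yl}-4-methylpent-3-en-1-one | CC(C)=CCC(=O)c1coc(-c2cc(OCOC)ccc2OCOC)c1
F5 | step 11 | (S)-1-{5-[2,5-bis(methoxymethoxy)phenyl]furan-3-yl}-4-methylpent-3-en-1-ol | CC(C)=CC[C@H](O)c1coc(-c2cc(OCOC)ccc2OCOC)c1
F6 | step 10 | (S,E)-1-[2,5-bis(methoxymethoxy)phenyl]-3-(hydroxymethyl)-7-methylocta-2,6-dien-4-ol | CC(C)=CC[C@H](O)/C(CO)=C/Cc1cc(OCOC)ccc1OCOC
F7 | step 10 | (S,E)-1-[2,5-bis(methoxymethoxy)phenyl]-3-{[(tert-butyldimethylsilyl)oxy]methyl}-7-methylocta-2,6-dien-4-ol | CC(C)=CC[C@H](O)/C(CO[Si](C)(C)C(C)(C)C)=C/Cc1cc(OCOC)ccc1OCOC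
F8 | step 10 | (S,E)-1-[2,5-bis(methoxymethoxy)phenyl]-3-{[(tert-butyldimethylsilyl)oxy]methyl}-7-methylocta-2,6-dien-4-yl 3-methylbut-2-enoate | CC(C)=CC[C@H](OC(=O)C=C(C)C)/C(CO[Si](C)(C)C(C)(C)C)=C/Cc1cc(OCOC)ccc1OCOC
F9 | step 12 | (S,Z)-1-(2,5-dihydroxyphenyl)-3-iodo-7-methylocta-2,6-dien-4-yl 3-methylbut-2-enoate | CC(C)=CC[C@H](OC(=O)C=C(C)C)/C(I)=C/Cc1cc(O)ccc1O
F10 | step 12 | (S,Z)-1-{2,5-bis[(tert-butyldimethylsilyl)oxy]phenyl}-3-iodo-7-methylocta-2,6-dien-4-yl 3-methylbut-2-enoate | CC(C)=CC[C@H](OC(=O)C=C(C)C)/C(I)=C/Cc1cc(O[Si](C)(C)C(C)(C)C)ccc1O[Si](C)(C)C(C)(C)C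
F11 | step 12 | (S,E)-1-{2,5-bis[(tert-butyldimethylsilyl)oxy]phenyl}-3-(hydroxymethyl)-7-methylocta-2,6-dien-4-yl 3-methylbut-2-enoate | CC(C)=CC[C@H](OC(=O)C=C(C)C)/C(CO)=C/Cc1cc(O[Si](C)(C)C(C)(C)C)ccc1O[Si](C)(C)C(C)(C)C
F12 | step 12 | (1S)-1-(5-{2,5-bis[(tert-butyldimethylsilyl)oxy]phenyl}-2,5-dihydrofuran-3-yl)-4-methylpent-3-en-1-yl 3-methylbut-2-enoate (both ring epimers) | CC(C)=CC[C@H](OC(=O)C=C(C)C)C1=CC(c2cc(O[Si](C)(C)C(C)(C)C)ccc2O[Si](C)(C)C(C)(C)C)OC1
F13 | step 12 | (S)-1-(5-{2,5-bis[(tert-butyldimethylsilyl)oxy]phenyl}furan-3-yl)-4-methylpent-3-en-1-yl 3-methylbut-2-enoate | CC(C)=CC[C@H](OC(=O)C=C(C)C)c1coc(-c2cc(O[Si](C)(C)C(C)(C)C)ccc2O[Si](C)(C)C(C)(C)C)c1
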